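**Retrosynthetic overview**
1. The only ring, the cyclopentenone, is closed in the key step: a Pd-catalysed carbonylative cascade joins vinyl iodide C10, CO (C9), the alkyne C8≡C7 and a (Z)-alkenylstannane (C6), making C9–C10, C8–C9 and C6–C7; there is no aldol at C7–C8.
2. Syn-acylpalladation followed by a retentive Stille capture fixes 7Z and carries 5Z in; 14Z comes from (Z)-oct-2-en-1-ol.
3. The (Z)-1-chloro-1-iodoalkene comes from a 1-chloroalkyne by alkoxide-directed trans-hydroalumination and iodination.
4. C12 (R) is set by Sharpless epoxidation of a (2Z)-enynol, followed by an epoxy chloride to alkyne fragmentation that never breaks the C12–O bond.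
5. The enynol comes from (Z)-1-bromooct-2-ene and propargyl alcohol, then trans-hydroalumination/iodination and Sonogashira coupling.

Assumption: prostanoid numbering is used for the target (ester carbon C1, ring C8–C12, carbinol C12, chain end C20); compounds 1, 3, 7, 17 and diethyl D-(−)-tartrate are bought.

**Route**

Step 1
Reactants: 1 (Z)-oct-2-en-1-ol
Product: 2 (Z)-1-bromooct-2-ene
Conditions: CBr4, PPh3, CH2Cl2, 0 °C
Reagents that add atoms: carbon tetrabromide, BrC(Br)(Br)Br
Why: Appel bromination displaces the primary allylic oxyphosphonium by SN2 at 0 °C, so the Z-alkene is kept.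

Step 2
Reactants: 2 (Z)-1-bromooct-2-ene; 3 prop-2-yn-1-ol
Product: 4 (5Z)-undec-5-en-2-yn-1-ol
Conditions: CuI (10 mol %), n-Bu4NI (10 mol %), K2CO3, DMF, rt
Reagents that add atoms: none
Why: Copper-acetylide allylic alkylation (Cu-catalysed coupling of a terminal alkyne with a primary allylic bromide) attacks the unsubstituted carbon under mild carbonate conditions, keeping the Z-alkene and tolerating the free hydroxyl.

Step 3
Reactants: 4 (5Z)-undec-5-en-2-yn-1-ol
Product: 6 (2Z,5Z)-3-iodoundeca-2,5-dien-1-ol, via cyclic vinylalanate 5 (not isolated)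
Conditions: NaAlH2(OCH2CH2OMe)2, THF, 0 °C to rt; then I2, −78 °C
Reagents that add atoms: iodine, [I][I]
Why: Alkoxide-directed trans-hydroalumination of the propargylic alcohol puts Al on C3 inside a five-membered alanate, and iodinolysis with retention gives iodine cis to CH2OH; the isolated Z-alkene is inert.

Step 4
Reactants: 6 (2Z,5Z)-3-iodoundeca-2,5-dien-1-ol; 7 ethynyltrimethylsilane
Product: 8 (2Z,5Z)-3-[(trimethylsilyl)ethynyl]undeca-2,5-dien-1-ol
Conditions: PdCl2(PPh3)2 (3 mol %), CuI (5 mol %), i-Pr2NH, THF, rt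
Reagents that add atoms: none
Why: Sonogashira coupling of the vinyl iodide proceeds with retention, so the alkynyl group stays cis to CH2OH.

Step 5
Reactants: 8 (2Z,5Z)-3-[(trimethylsilyl)ethynyl]undeca-2,5-dien-1-ol
Product: 9 [(2R,3S)-3-[(2Z)-oct-2-en-1-yl]-3-[(trimethylsilyl)ethynyl]oxiran-2-yl]methanol
Conditions: Ti(OiPr)4 (10 mol %), diethyl D-(−)-tartrate (12 mol %), t-BuOOH, 4 Å molecular sieves, CH2Cl2, −20 °C
Reagents that add atoms: tert-butyl hydroperoxide, CC(C)(C)OO
Why: Katsuki–Sharpless asymmetric epoxidation touches only the allylic alkene; the D-tartrate delivers oxygen to the face that makes the CH carbon 2R (mirror of the 2S sense of the L-tartrate), and with the alkynyl group cis to CH2OH this fixes the quaternary carbon that becomes C12 in the sense needed for 12R.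

Step 6
Reactants: 9 [(2R,3S)-3-[(2Z)-oct-2-en-1-yl]-3-[(trimethylsilyl)ethynyl]oxiran-2-yl]methanol
Product: 10 (2S,3S)-3-(chloromethyl)-2-[(2Z)-oct-2-en-1-yl]-2-[(trimethylsilyl)ethynyl]oxirane
Conditions: PPh3, CCl4, NaHCO3, reflux
Reagents that add atoms: tetrachloromethane, ClC(Cl)(Cl)Cl
Why: Appel chlorination of the primary alcohol under buffered neutral conditions leaves the epoxide and both stereocentres untouched (the descriptor at the CH carbon changes only because CH2Cl outranks the ring carbon).

Step 7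
Reactants: 10 (2S,3S)-3-(chloromethyl)-2-[(2Z)-oct-2-en-1-yl]-2-[(trimethylsilyl)ethynyl]oxirane
Product: 12 (3S)-1-chloro-3-[(2Z)-oct-2-en-1-yl]-5-(trimethylsilyl)penta-1,4-diyn-3-ol, via dilithium alkynide alkoxide 11 (not isolated)
Conditions: n-BuLi (3.0 equiv), THF, −78 to −40 °C; then N-chlorosuccinimide, −78 to 0 °C; aq NH4Cl
Reagents that add atoms: N-chlorosuccinimide, O=C1CCC(=O)N1Cl
Why: Takano–Yadav fragmentation (α-deprotonation of CH2Cl, β-elimination that opens the epoxide at the C–O bond remote from the quaternary carbon, then loss of HCl) gives the lithium acetylide with the C12–O bond and its configuration intact, and electrophilic chlorination of the acetylide by NCS gives the 1-chloroalkyne.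

Step 8
Reactants: 12 (3S)-1-chloro-3-[(2Z)-oct-2-en-1-yl]-5-(trimethylsilyl)penta-1,4-diyn-3-ol
Product: 14 (1Z,3R,5Z)-1-chloro-1-iodo-3-[(trimethylsilyl)ethynyl]undeca-1,5-dien-3-ol, via cyclic chlorovinylalanate 13 (not isolated)
Conditions: LiAlH4 (1.0 equiv), THF, −40 to −20 °C; then I2, −78 °C
Reagents that add atoms: iodine, [I][I]
Why: Alkoxide-directed trans-hydroalumination of the electrophilic 1-chloroalkyne (Zweifel-type) delivers hydride to the carbon next to the carbinol and holds Al on the chlorine-bearing carbon cis to the carbinol in a five-membered alanate, so iodinolysis with retention gives iodine cis to C12; the silylalkyne reacts far more slowly at this temperature.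

Step 9
Reactants: 14 (1Z,3R,5Z)-1-chloro-1-iodo-3-[(trimethylsilyl)ethynyl]undeca-1,5-dien-3-ol
Product: 15 (1Z,3R,5Z)-1-chloro-3-ethynyl-1-iodoundeca-1,5-dien-3-ol
Conditions: K2CO3 (20 mol %), MeOH, 0 °C
Reagents that add atoms: none
Why: Base-catalysed methanolysis cleaves the C(sp)–Si bond selectively; the dihaloalkene and the stereocentre are not affected at 0 °C.

Step 10
Reactants: 15 (1Z,3R,5Z)-1-chloro-3-ethynyl-1-iodoundeca-1,5-dien-3-ol
Product: 16 {[(1Z,3R,5Z)-1-chloro-3-ethynyl-1-iodoundeca-1,5-dien-3-yl]oxy}trimethylsilane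
Conditions: Me3SiOTf, 2,6-lutidine, CH2Cl2, −78 °C
Reagents that add atoms: trimethylsilyl trifluoromethanesulfonate, C[Si](C)(C)OS(=O)(=O)C(F)(F)F
Why: Silyl triflate silylation of the hindered tertiary alcohol masks the hydroxyl, which would otherwise trap the acylpalladium of step 13 as a butenolide.

Step 11
Reactants: 17 methyl hex-5-ynoate
Product: 18 methyl 6-(tributylstannyl)hex-5-ynoate
Conditions: Bu3SnOMe, ZnBr2 (5 mol %), THF, rt
Reagents that add atoms: tributyltin methoxide, CCCC[Sn](CCCC)(CCCC)OC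
Why: ZnBr2-catalysed stannylation of the terminal alkyne by the tin methoxide (loss of methanol) needs no strong base, so the ester survives.

Step 12
Reactants: 18 methyl 6-(tributylstannyl)hex-5-ynoate
Product: 20 methyl (5Z)-6-(tributylstannyl)hex-5-enoate, via alkenylzirconocene 19 (not isolated)
Conditions: Cp2Zr(H)Cl (1.2 equiv), THF, rt; then H2O
Reagents that add atoms: none
Why: Syn-hydrozirconation of the stannylalkyne puts Zr on the tin-bearing carbon, and protonolysis with retention leaves the chain and tin cis, giving the (Z)-alkenylstannane; the alkyne reacts much faster than the ester.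

Step 13
Reactants: 16 {[(1Z,3R,5Z)-1-chloro-3-ethynyl-1-iodoundeca-1,5-dien-3-yl]oxy}trimethylsilane; 20 methyl (5Z)-6-(tributylstannyl)hex-5-enoate
Product: 21 methyl (5Z,7Z,12R,14Z)-10-chloro-9-oxo-12-[(trimethylsilyl)oxy]prosta-5,7,10,14-tetraen-1-oate
Conditions: Pd2(dba)3 (5 mol %), AsPh3 (20 mol %), CO (1 atm), THF (0.02 M), 50 °C
Reagents that add atoms: carbon monoxide, [C-]#[O+]
Why: Proposed new method: zerovalent palladium inserts into the C–I bond only, CO insertion gives a (Z)-acylpalladium that adds syn across the tethered terminal alkyne in a 5-exo-dig cyclic acylpalladation (closing the cyclopentenone and leaving an O-chelated alkenylpalladium at C7 that has no β-hydrogen), and Stille transmetalation with reductive elimination, retentive at both carbons, places C6 cis to the C9 carbonyl (7Z) while keeping 5Z and leaving C12 untouched; the closest known reaction types are cyclic acylpalladation of alkynes, carbonylative Stille coupling and cyclisation–anion-capture cascades.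

Step 14
Reactants: 21 methyl (5Z,7Z,12R,14Z)-10-chloro-9-oxo-12-[(trimethylsilyl)oxy]prosta-5,7,10,14-tetraen-1-oate
Product: 22 methyl (5Z,7Z,12R,14Z)-10-chloro-12-hydroxy-9-oxoprosta-5,7,10,14-tetraen-1-oate
Conditions: 1 M HCl, THF, 0 °C
Reagents that add atoms: none
Why: Mild acid hydrolysis of the tertiary trimethylsilyl ether; the carbinol cannot ionise next to the cross-conjugated dienone, and the methyl ester and alkene geometries are stable under these conditions.

**Compound list**
1 | (Z)-oct-2-en-1-ol | CCCCC/C=C\CO | starting material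
2 | (Z)-1-bromooct-2-ene | CCCCC/C=C\CBr | intermediate
3 | prop-2-yn-1-ol | C#CCO | starting material
4 | (5Z)-undec-5-en-2-yn-1-ol | OCC#CC/C=C\CCCCC | intermediate
5 | cyclic vinylalanate: sodium 2,2-bis(2-methoxyethoxy)-3-[(2Z)-oct-2-en-1-yl]-2,5-dihydro-1,2-oxaluminol-2-uide (not isolated) | [Na+].COCCO[Al-]1(OCCOC)OCC=C1C/C=C\CCCCC | intermediate
6 | (2Z,5Z)-3-iodoundeca-2,5-dien-1-ol | I/C(=C\CO)C/C=C\CCCCC | intermediate
7 | ethynyltrimethylsilane | C#C[Si](C)(C)C | starting material
8 | (2Z,5Z)-3-[(trimethylsilyl)ethynyl]undeca-2,5-dien-1-ol | C[Si](C)(C)C#C/C(=C\CO)C/C=C\CCCCC | intermediate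
9 | [(2R,3S)-3-[(2Z)-oct-2-en-1-yl]-3-[(trimethylsilyl)ethynyl]oxiran-2-yl]methanol | OC[C@H]1O[C@]1(C#C[Si](C)(C)C)C/C=C\CCCCC | intermediate
10 | (2S,3S)-3-(chloromethyl)-2-[(2Z)-oct-2-en-1-yl]-2-[(trimethylsilyl)ethynyl]oxirane | ClC[C@H]1O[C@]1(C#C[Si](C)(C)C)C/C=C\CCCCC | intermediate
11 | dilithium alkynide alkoxide: C,O-dilithio derivative of (3R)-3-[(2Z)-oct-2-en-1-yl]-1-(trimethylsilyl)penta-1,4-diyn-3-ol (not isolated) | [Li]C#C[C@@](O[Li])(C#C[Si](C)(C)C)C/C=C\CCCCC | intermediate
12 | (3S)-1-chloro-3-[(2Z)-oct-2-en-1-yl]-5-(trimethylsilyl)penta-1,4-diyn-3-ol | ClC#C[C@@](O)(C#C[Si](C)(C)C)C/C=C\CCCCC | intermediate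
13 | cyclic chlorovinylalanate: lithium salt of the five-membered O–Al–C alanate, Al on the chlorine-bearing carbon (not isolated) | [Li+].ClC1=C[C@@](C#C[Si](C)(C)C)(C/C=C\CCCCC)O[AlH2-]1 | intermediate
14 | (1Z,3R,5Z)-1-chloro-1-iodo-3-[(trimethylsilyl)ethynyl]undeca-1,5-dien-3-ol | I/C(Cl)=C\[C@@](O)(C#C[Si](C)(C)C)C/C=C\CCCCC | intermediate
15 | (1Z,3R,5Z)-1-chloro-3-ethynyl-1-iodoundeca-1,5-dien-3-ol | I/C(Cl)=C\[C@@](O)(C#C)C/C=C\CCCCC | intermediate
16 | {[(1Z,3R,5Z)-1-chloro-3-ethynyl-1-iodoundeca-1,5-dien-3-yl]oxy}trimethylsilane | I/C(Cl)=C\[C@@](O[Si](C)(C)C)(C#C)C/C=C\CCCCC | intermediate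
17 | methyl hex-5-ynoate | COC(=O)CCCC#C | starting material
18 | methyl 6-(tributylstannyl)hex-5-ynoate | COC(=O)CCCC#C[Sn](CCCC)(CCCC)CCCC | intermediate
19 | alkenylzirconocene: chlorobis(cyclopentadienyl)[(1Z)-6-methoxy-6-oxo-1-(tributylstannyl)hex-1-en-1-yl]zirconium (not isolated) | COC(=O)CCC/C=C(\[Sn](CCCC)(CCCC)CCCC)[Zr](Cl)(C1C=CC=C1)C1C=CC=C1 | intermediate
20 | methyl (5Z)-6-(tributylstannyl)hex-5-enoate | COC(=O)CCC/C=C\[Sn](CCCC)(CCCC)CCCC | intermediate
21 | methyl (5Z,7Z,12R,14Z)-10-chloro-9-oxo-12-[(trimethylsilyl)oxy]prosta-5,7,10,14-tetraen-1-oate | CCCCC/C=C\C[C@@]1(O[Si](C)(C)C)C=C(Cl)C(=O)/C1=C\C=C/CCCC(=O)OC | intermediate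
22 | methyl (5Z,7Z,12R,14Z)-10-chloro-12-hydroxy-9-oxoprosta-5,7,10,14-tetraen-1-oate (the target chlorovulone) | CCCCC/C=C\C[C@@]1(O)C=C(Cl)C(=O)/C1=C\C=C/CCCC(=O)OC | target

**Step count**
Total: 14 steps. Longest linear sequence: 12 steps (steps 1–10, 13, 14); steps 11–12 make the stannane.

**Three steps most likely to fail, with fallbacks**

Step 13 (carbonylative cascade). The alkenylpalladium formed after ring closure may insert a second CO faster than it transmetallates, or the stannane may capture the first acylpalladium before cyclisation. The fallback uses the second CO insertion and moves the last C–C bond formation from C6–C7 (Stille) to C5=C6 (Wittig). It sets out from 16: Pd(PPh3)4, CO (3 atm) and Et3SiH added slowly by syringe pump give, by the same ring closure followed by CO insertion and hydride capture, the (2Z)-keto-enal (2Z)-2-[(5R)-3-chloro-5-[(2Z)-oct-2-en-1-yl]-2-oxo-5-[(trimethylsilyl)oxy]cyclopent-3-en-1-ylidene]acetaldehyde F1, whose formyl group is cis to the ring carbonyl. A salt-free Wittig reaction at −78 °C in THF with the ylide methyl 5-(triphenyl-λ5-phosphanylidene)pentanoate F2, made from (4-methoxy-4-oxobutyl)triphenylphosphonium bromide and NaN(SiMe3)2, reacts at the aldehyde only and gives the 5Z alkene. The fallback comes back to the route at 21.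

Step 8 (directed hydroalumination/iodination). The alkoxide may also pass hydride to the silylalkyne on the same carbinol, or the α-chloroalkenylalanate may decompose before iodination. The fallback removes the alkoxide as a control element and relies on substrate-controlled, intermolecular hydride attack. It sets out from 12: Me3SiOTf and 2,6-lutidine give the bis-silyl chloroalkyne {[(3S)-1-chloro-3-[(2Z)-oct-2-en-1-yl]-5-(trimethylsilyl)penta-1,4-diyn-3-yl]oxy}trimethylsilane F3. LiAlH4 in THF at −30 °C then adds trans to the polarised 1-chloroalkyne only (the unactivated silylalkyne is inert), and I2 at −78 °C gives the chloroiodoalkene {[(1Z,3R,5Z)-1-chloro-1-iodo-3-[(trimethylsilyl)ethynyl]undeca-1,5-dien-3-yl]oxy}trimethylsilane F4. K2CO3 in MeOH removes both silyl groups, and the fallback comes back to the route at 15.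

Step 7 (one-pot fragmentation/chlorination). NCS may be consumed by the lithium alkoxide, or the dilithio species may give mixtures. The fallback separates the two events and chlorinates through a silver acetylide under neutral conditions. It sets out from 10: LiN(iPr)2 (3 equiv) in THF at −78 to −30 °C, then aqueous NH4Cl, gives the isolated terminal alkyne (3R)-3-[(2Z)-oct-2-en-1-yl]-1-(trimethylsilyl)penta-1,4-diyn-3-ol F5. NCS with AgOAc (10 mol %) in acetone at rt chlorinates the terminal alkyne carbon and tolerates the free tertiary alcohol, and the fallback comes back to the route at 12.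

**Further compounds**
F1 | step 13 | (2Z)-2-[(5R)-3-chloro-5-[(2Z)-oct-2-en-1-yl]-2-oxo-5-[(trimethylsilyl)oxy]cyclopent-3-en-1-ylidene]acetaldehyde | CCCCC/C=C\C[C@@]1(O[Si](C)(C)C)C=C(Cl)C(=O)/C1=C\C=O
F2 | step 13 | methyl 5-(triphenyl-λ5-phosphanylidene)pentanoate | COC(=O)CCCC=P(c1ccccc1)(c1ccccc1)c1ccccc1
F3 | step 8 | {[(3S)-1-chloro-3-[(2Z)-oct-2-en-1-yl]-5-(trimethylsilyl)penta-1,4-diyn-3-yl]oxy}trimethylsilane | ClC#C[C@@](O[Si](C)(C)C)(C#C[Si](C)(C)C)C/C=C\CCCCC
F4 | step 8 | {[(1Z,3R,5Z)-1-chloro-1-iodo-3-[(trimethylsilyl)ethynyl]undeca-1,5-dien-3-yl]oxy}trimethylsilane | I/C(Cl)=C\[C@@](O[Si](C)(C)C)(C#C[Si](C)(C)C)C/C=C\CCCCC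
F5 | step 7 | (3R)-3-[(2Z)-oct-2-en-1-yl]-1-(trimethylsilyl)penta-1,4-diyn-3-ol | C#C[C@@](O)(C#C[Si](C)(C)C)C/C=C\CCCCC
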